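The route rests on disconnecting ring A (the isocoumarin) at two adjacent ring carbons: C8, which carries the diaryl ether oxygen, and C8a, which carries the lactone carbonyl C1, with C4a on the far side still bearing a halogen. One operation joins 3-chloro-5-methoxybenzyne, the phenoxide of a fully protected ring B and carbon dioxide, making the crowded C8–O bond and the C8a–C1 bond together, while chlorine both steers the addition and remains as the handle for the C4a–C4 bond. The precursors are an ortho-silylaryl triflate (aryne source) and a ring B phenol carrying benzyl ethers, a benzyl ester and a dioxolane-masked side-chain ketone.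

Key step: step 9

Remark: the target has no stereocentre, so no step sets configuration; orsellinic acid is taken as purchasable, which avoids a later ester exchange.

Step 1
Reactants: 1 2-chloro-4-methoxyphenol
Product: 2 2-bromo-6-chloro-4-methoxyphenol
Conditions: NBS, i-Pr2NH (cat.), CH2Cl2, 0 °C
Reagents that add atoms: N-bromosuccinimide, O=C1CCC(=O)N1Br
Why: Electrophilic aromatic bromination should enter ortho to the free hydroxyl, the strongest activator, because the para position is blocked by methoxy and the other ortho position by chlorine, and the amine catalyst favours ortho attack on phenols.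

Step 2
Reactants: 2 2-bromo-6-chloro-4-methoxyphenol
Product: 5 2-chloro-4-methoxy-6-(trimethylsilyl)phenyl trifluoromethanesulfonate, via aryl silyl ether 3 (not isolated), via lithium phenoxide 4 (not isolated)
Conditions: HMDS, THF, 70 °C, then evaporation; n-BuLi, THF, −78 °C; Tf2O, −78 °C to rt
Reagents that add atoms: hexamethyldisilazane, C[Si](C)(C)N[Si](C)(C)C; trifluoromethanesulfonic anhydride, O=S(=O)(OS(=O)(=O)C(F)(F)F)C(F)(F)F
Why: This is the standard sequence to ortho-silylaryl triflates: O-silylation, then bromine–lithium exchange (much faster at bromine than at chlorine) triggers the retro-Brook shift of silicon from oxygen to carbon, and the lithium phenoxide is triflated in the same flask.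

Step 3
Reactants: 6 orsellinic acid (2,4-dihydroxy-6-methylbenzoic acid)
Product: 7 benzyl 2,4-bis(benzyloxy)-6-methylbenzoate
Conditions: BnBr, K2CO3, DMF, rt then 60 °C
Reagents that add atoms: benzyl bromide, BrCc1ccccc1
Why: Williamson-type alkylation of the carboxylate and both phenoxides; the carboxylate reacts first at room temperature, which removes the risk of decarboxylation before the flask is warmed to complete the hydrogen-bonded 2-hydroxyl.

Step 4
Reactants: 7 benzyl 2,4-bis(benzyloxy)-6-methylbenzoate
Product: 8 benzyl 4,6-bis(benzyloxy)-3-bromo-2-methylbenzoate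
Conditions: NBS, MeCN, 0 °C to rt, dark
Reagents that add atoms: N-bromosuccinimide, O=C1CCC(=O)N1Br
Why: Electrophilic aromatic bromination of the resorcinol diether should enter next to the methyl group, para to one benzyloxy group and ortho to the other, as orcinol diethers brominate there in preference to the site flanked by both ether oxygens; dark polar conditions suppress benzylic radical bromination.

Step 5
Reactants: 9 hexanoyl chloride
Product: 10 N-methoxy-N-methylhexanamide
Conditions: MeNHOMe·HCl, K2CO3, CH2Cl2/H2O, 0 °C to rt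
Reagents that add atoms: N,O-dimethylhydroxylamine hydrochloride, CNOC.Cl
Why: Schotten–Baumann acylation gives the Weinreb amide, the acyl donor that stops cleanly at the ketone in the next step.

Step 6
Reactants: 8 benzyl 4,6-bis(benzyloxy)-3-bromo-2-methylbenzoate; 10 N-methoxy-N-methylhexanamide
Product: 12 benzyl 4,6-bis(benzyloxy)-3-bromo-2-(2-oxoheptyl)benzoate, via benzylic lithium compound 11 (not isolated)
Conditions: LiN(i-Pr)2 (LDA), THF, −78 °C; then 10, −78 to −40 °C; aq. NH4Cl
Reagents that add atoms: none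
Why: Lateral lithiation of the ortho-toluate (the benzylic anion is stabilised through the ring by the ester, and the ring bromide has no ortho hydrogen and is inert to the amide base) followed by Weinreb ketone synthesis, which excludes over-addition.

Step 7
Reactants: 12 benzyl 4,6-bis(benzyloxy)-3-bromo-2-(2-oxoheptyl)benzoate
Product: 13 benzyl 4,6-bis(benzyloxy)-3-bromo-2-[(2-pentyl-1,3-dioxolan-2-yl)methyl]benzoate
Conditions: (TMSOCH2)2, TMSOTf (cat.), CH2Cl2, −78 to −20 °C; pyridine quench
Reagents that add atoms: 1,2-bis(trimethylsilyloxy)ethane, C[Si](C)(C)OCCO[Si](C)(C)C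
Why: Ketalisation with the bis-silyl ether of ethylene glycol under catalytic TMSOTf masks the ketone at low temperature, without the heat and protic acid that could close the keto ester to an isocoumarin.

Step 8
Reactants: 13 benzyl 4,6-bis(benzyloxy)-3-bromo-2-[(2-pentyl-1,3-dioxolan-2-yl)methyl]benzoate
Product: 15 benzyl 4,6-bis(benzyloxy)-3-hydroxy-2-[(2-pentyl-1,3-dioxolan-2-yl)methyl]benzoate, via pinacol boronate 14 (not isolated)
Conditions: pinacolborane, PdCl2(MeCN)2 (3 mol %), SPhos, Et3N, 1,4-dioxane, 100 °C; then H2O2, aq. NaOH, THF, 0 °C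
Reagents that add atoms: hydrogen peroxide, OO; pinacolborane, CC1(C)OBOC1(C)C (its boron stays only in 14)
Why: Pd-catalysed Miyaura-type borylation with pinacolborane and a bulky biaryl phosphine tolerates two ortho substituents, esters and ketals, and alkaline peroxide oxidation of the carbon–boron bond then gives the phenol at the same carbon.

Step 9
Reactants: 15 benzyl 4,6-bis(benzyloxy)-3-hydroxy-2-[(2-pentyl-1,3-dioxolan-2-yl)methyl]benzoate; 5 2-chloro-4-methoxy-6-(trimethylsilyl)phenyl trifluoromethanesulfonate; 16 carbon dioxide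
Product: 20 2-{4,6-bis(benzyloxy)-3-[(benzyloxy)carbonyl]-2-[(2-pentyl-1,3-dioxolan-2-yl)methyl]phenoxy}-6-chloro-4-methoxybenzoic acid, via potassium phenoxide 17 (not isolated), via aryne 18 (not isolated), via aryl anion 19 (not isolated)
Conditions: KH, THF, 0 °C; then KF, 18-crown-6, CO2 (1 atm), slow addition of 5, 0 °C to rt; cold aq. citric acid work-up
Reagents that add atoms: none
Why: Proposed new method: fluoride removes the silyl group of 5 and triflate departs to give aryne 18; phenoxide 17, made beforehand with KH so that its proton leaves as hydrogen, adds to the aryne carbon remote from chlorine, and the resulting aryl anion 19 is captured by CO2 before it can be protonated. The closest known reaction types are the three-component coupling of arynes with amines and CO2 to anthranilic acids and the regioselective O-arylation of phenols by 3-haloarynes. No ring is closed and no stereocentre is formed. Regioselectivity is needed and is secured by chlorine, whose inductive pull distorts the aryne so that the nucleophile enters at the future C8 and the charge develops at C8a beside chlorine. Chemoselectivity for carboxylation over protonation and over loss of chloride is sought through a proton-free medium (THF instead of an acidic solvent, no free hydroxyl, ketone masked as dioxolane so that no enolisable or electrophilic carbonyl is within reach), a CO2 atmosphere and slow addition of 5.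

Step 10
Reactants: 20 2-{4,6-bis(benzyloxy)-3-[(benzyloxy)carbonyl]-2-[(2-pentyl-1,3-dioxolan-2-yl)methyl]phenoxy}-6-chloro-4-methoxybenzoic acid
Product: 21 tert-butyl 2-{4,6-bis(benzyloxy)-3-[(benzyloxy)carbonyl]-2-[(2-pentyl-1,3-dioxolan-2-yl)methyl]phenoxy}-6-chloro-4-methoxybenzoate
Conditions: t-BuOC(=NH)CCl3, CH2Cl2/cyclohexane, rt
Reagents that add atoms: tert-butyl 2,2,2-trichloroacetimidate, CC(C)(C)OC(=N)C(Cl)(Cl)Cl
Why: O-Alkylation with the trichloroacetimidate esterifies through a tert-butyl cation, so shielding of the carbonyl does not matter and the dioxolane survives; this ester keeps a carboxylate away from the alkyne during coupling and later leaves as isobutene.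

Step 11
Reactants: 21 tert-butyl 2-{4,6-bis(benzyloxy)-3-[(benzyloxy)carbonyl]-2-[(2-pentyl-1,3-dioxolan-2-yl)methyl]phenoxy}-6-chloro-4-methoxybenzoate; 22 hept-1-yne
Product: 23 tert-butyl 2-{4,6-bis(benzyloxy)-3-[(benzyloxy)carbonyl]-2-[(2-pentyl-1,3-dioxolan-2-yl)methyl]phenoxy}-6-(hept-1-yn-1-yl)-4-methoxybenzoate
Conditions: PdCl2(MeCN)2 (5 mol %), XPhos, Cs2CO3, MeCN, 80 °C, slow addition of 22
Reagents that add atoms: none
Why: Copper-free Sonogashira coupling with a bulky biaryl phosphine is the established way to couple aryl chlorides with terminal alkynes, and the ortho ester lowers the barrier to oxidative addition.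

Step 12
Reactants: 23 tert-butyl 2-{4,6-bis(benzyloxy)-3-[(benzyloxy)carbonyl]-2-[(2-pentyl-1,3-dioxolan-2-yl)methyl]phenoxy}-6-(hept-1-yn-1-yl)-4-methoxybenzoate
Product: 25 benzyl 4,6-bis(benzyloxy)-3-[(6-methoxy-1-oxo-3-pentyl-1H-isochromen-8-yl)oxy]-2-(2-oxoheptyl)benzoate, via dioxolane isocoumarin 24 (not isolated)
Conditions: AuCl(PPh3) (5 mol %), AgOTf (5 mol %), CH2Cl2, rt; then 1 M HCl, THF, rt
Reagents that add atoms: water, O
Why: π-Acid-catalysed 6-endo-dig cyclisation: the ester carbonyl oxygen attacks the distal alkyne carbon (the electrophilic, alkyl-bearing terminus of the conjugated system), isobutene is lost and protodeauration gives the isocoumarin, after which dilute aqueous acid hydrolyses the dioxolane while benzyl groups and lactone stay.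

Step 13
Reactants: 25 benzyl 4,6-bis(benzyloxy)-3-[(6-methoxy-1-oxo-3-pentyl-1H-isochromen-8-yl)oxy]-2-(2-oxoheptyl)benzoate
Product: 26 beta-collatolic acid, 4,6-dihydroxy-3-[(6-methoxy-1-oxo-3-pentyl-1H-isochromen-8-yl)oxy]-2-(2-oxoheptyl)benzoic acid
Conditions: H2 (1 atm), Pd/C (10 %), EtOAc, rt, stopped after three equivalents of H2
Reagents that add atoms: none
Why: Hydrogenolysis of the benzyl ester and both benzyl aryl ethers is fast at one atmosphere, whereas the trisubstituted enol-lactone double bond of ring A is expected to be reduced much more slowly, so the reaction is stopped once the benzyl groups are gone.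

Compound list
1 | 2-chloro-4-methoxyphenol | COc1ccc(O)c(Cl)c1 | starting material
2 | 2-bromo-6-chloro-4-methoxyphenol | COc1cc(Cl)c(O)c(Br)c1 | intermediate
3 | (2-bromo-6-chloro-4-methoxyphenoxy)trimethylsilane | COc1cc(Cl)c(O[Si](C)(C)C)c(Br)c1 | intermediate (not isolated)
4 | lithium 2-chloro-4-methoxy-6-(trimethylsilyl)phenoxide | COc1cc(Cl)c([O-])c([Si](C)(C)C)c1.[Li+] | intermediate (not isolated)
5 | 2-chloro-4-methoxy-6-(trimethylsilyl)phenyl trifluoromethanesulfonate | COc1cc(Cl)c(OS(=O)(=O)C(F)(F)F)c([Si](C)(C)C)c1 | intermediate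
6 | orsellinic acid (2,4-dihydroxy-6-methylbenzoic acid) | Cc1cc(O)cc(O)c1C(=O)O | starting material
7 | benzyl 2,4-bis(benzyloxy)-6-methylbenzoate | Cc1cc(OCc2ccccc2)cc(OCc3ccccc3)c1C(=O)OCc1ccccc1 | intermediate
8 | benzyl 4,6-bis(benzyloxy)-3-bromo-2-methylbenzoate | Cc1c(Br)c(OCc2ccccc2)cc(OCc3ccccc3)c1C(=O)OCc1ccccc1 | intermediate
9 | hexanoyl chloride | CCCCCC(=O)Cl | starting material
10 | N-methoxy-N-methylhexanamide | CCCCCC(=O)N(C)OC | intermediate
11 | {2-[(benzyloxy)carbonyl]-3,5-bis(benzyloxy)-6-bromophenyl}methyllithium | [Li]Cc1c(Br)c(OCc2ccccc2)cc(OCc3ccccc3)c1C(=O)OCc1ccccc1 | intermediate (not isolated)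
12 | benzyl 4,6-bis(benzyloxy)-3-bromo-2-(2-oxoheptyl)benzoate | CCCCCC(=O)Cc1c(Br)c(OCc2ccccc2)cc(OCc3ccccc3)c1C(=O)OCc1ccccc1 | intermediate
13 | benzyl 4,6-bis(benzyloxy)-3-bromo-2-[(2-pentyl-1,3-dioxolan-2-yl)methyl]benzoate | CCCCCC1(Cc2c(Br)c(OCc3ccccc3)cc(OCc4ccccc4)c2C(=O)OCc2ccccc2)OCCO1 | intermediate
14 | benzyl 4,6-bis(benzyloxy)-2-[(2-pentyl-1,3-dioxolan-2-yl)methyl]-3-(4,4,5,5-tetramethyl-1,3,2-dioxaborolan-2-yl)benzoate | CCCCCC1(Cc2c(B3OC(C)(C)C(C)(C)O3)c(OCc3ccccc3)cc(OCc4ccccc4)c2C(=O)OCc2ccccc2)OCCO1 | intermediate (not isolated)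
15 | benzyl 4,6-bis(benzyloxy)-3-hydroxy-2-[(2-pentyl-1,3-dioxolan-2-yl)methyl]benzoate (ring B phenol) | Oc1c(OCc2ccccc2)cc(OCc3ccccc3)c(C(=O)OCc4ccccc4)c1CC5(CCCCC)OCCO5 | intermediate
16 | carbon dioxide | O=C=O | starting material
17 | potassium phenoxide of 15 | [K+].[O-]c1c(OCc2ccccc2)cc(OCc3ccccc3)c(C(=O)OCc4ccccc4)c1CC5(CCCCC)OCCO5 | intermediate (not isolated)
18 | 3-chloro-5-methoxybenzyne | COC1=CC#CC(Cl)=C1 | intermediate (not isolated)
19 | arylpotassium formed by addition of 17 to 18 (potassium on the carbon between chlorine and the aryloxy group) | COc1cc(Cl)c([K])c(Oc2c(OCc3ccccc3)cc(OCc4ccccc4)c(C(=O)OCc5ccccc5)c2CC6(CCCCC)OCCO6)c1 | intermediate (not isolated)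
20 | 2-{4,6-bis(benzyloxy)-3-[(benzyloxy)carbonyl]-2-[(2-pentyl-1,3-dioxolan-2-yl)methyl]phenoxy}-6-chloro-4-methoxybenzoic acid | COc1cc(Cl)c(C(=O)O)c(Oc2c(OCc3ccccc3)cc(OCc4ccccc4)c(C(=O)OCc5ccccc5)c2CC6(CCCCC)OCCO6)c1 | intermediate
21 | tert-butyl ester of 20 | COc1cc(Cl)c(C(=O)OC(C)(C)C)c(Oc2c(OCc3ccccc3)cc(OCc4ccccc4)c(C(=O)OCc5ccccc5)c2CC6(CCCCC)OCCO6)c1 | intermediate
22 | hept-1-yne | CCCCCC#C | starting material
23 | tert-butyl 2-{4,6-bis(benzyloxy)-3-[(benzyloxy)carbonyl]-2-[(2-pentyl-1,3-dioxolan-2-yl)methyl]phenoxy}-6-(hept-1-yn-1-yl)-4-methoxybenzoate | CCCCCC#Cc1cc(OC)cc(Oc2c(OCc3ccccc3)cc(OCc4ccccc4)c(C(=O)OCc5ccccc5)c2CC6(CCCCC)OCCO6)c1C(=O)OC(C)(C)C | intermediate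
24 | benzyl 4,6-bis(benzyloxy)-3-[(6-methoxy-1-oxo-3-pentyl-1H-isochromen-8-yl)oxy]-2-[(2-pentyl-1,3-dioxolan-2-yl)methyl]benzoate | CCCCCc1cc2cc(OC)cc(Oc3c(OCc4ccccc4)cc(OCc5ccccc5)c(C(=O)OCc6ccccc6)c3CC7(CCCCC)OCCO7)c2c(=O)o1 | intermediate (not isolated)
25 | benzyl 4,6-bis(benzyloxy)-3-[(6-methoxy-1-oxo-3-pentyl-1H-isochromen-8-yl)oxy]-2-(2-oxoheptyl)benzoate | CCCCCC(=O)Cc1c(Oc2cc(OC)cc3cc(CCCCC)oc(=O)c23)c(OCc2ccccc2)cc(OCc2ccccc2)c1C(=O)OCc1ccccc1 | intermediate
26 | beta-collatolic acid, 4,6-dihydroxy-3-[(6-methoxy-1-oxo-3-pentyl-1H-isochromen-8-yl)oxy]-2-(2-oxoheptyl)benzoic acid | CCCCCC(=O)Cc1c(Oc2cc(OC)cc3cc(CCCCC)oc(=O)c23)c(O)cc(O)c1C(=O)O | target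

Total step count: 13. Longest linear sequence: 10 steps (steps 3, 4, 6, 7, 8, 9, 10, 11, 12 and 13, from orsellinic acid 6).

Steps most likely to fail

Step 9 (proposed new method). The aryl anion may be protonated or may expel chloride before it meets CO2, or the phenoxide may be held back as its carbonate and add too slowly to the aryne. The fallback uses known chemistry, sets out from phenol 15 and rejoins the route at acid 20. Purchased 3-chloro-5-fluoroanisole (COc1cc(F)cc(Cl)c1) is lithiated between the two halogens with LDA in THF at −78 °C and formylated with DMF to give 2-chloro-6-fluoro-4-methoxybenzaldehyde F1. The phenoxide of 15 (K2CO3, DMF, 80 °C) then displaces fluoride, activated by the ortho formyl group, in a nucleophilic aromatic substitution to give benzyl 4,6-bis(benzyloxy)-3-(3-chloro-2-formyl-5-methoxyphenoxy)-2-[(2-pentyl-1,3-dioxolan-2-yl)methyl]benzoate F2. Pinnick oxidation (NaClO2, NaH2PO4, 2-methylbut-2-ene, t-BuOH/H2O) converts the aldehyde into acid 20.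

Step 11. Oxidative addition into the hindered, electron-rich carbon–chlorine bond may be slow, and the terminal alkyne may oligomerise under hot carbonate. The fallback sets out from chloride 21 and hept-1-yne 22 and comes back at alkyne 23 by a Negishi coupling. Alkyne 22 is deprotonated with n-BuLi and transmetalated with ZnCl2 to hept-1-yn-1-ylzinc chloride F3, which is coupled with 21 using Pd(OAc)2 and XPhos in THF at 60 °C. The preformed zinc acetylide removes both the base and the free alkyne from the coupling.

Step 8. Transmetalation at the crowded palladium centre may be slow, so that reduction of the carbon–bromine bond takes over. The fallback sets out from bromide 13 and comes back at boronate 14. Bromine–lithium exchange with n-BuLi in THF at −95 °C gives benzyl 4,6-bis(benzyloxy)-3-lithio-2-[(2-pentyl-1,3-dioxolan-2-yl)methyl]benzoate F4, which is trapped within minutes by 2-isopropoxy-4,4,5,5-tetramethyl-1,3,2-dioxaborolane; the hindered ester should not be attacked at this temperature. The peroxide oxidation of step 8 then gives 15.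

Further compounds
F1 | step 9 | 2-chloro-6-fluoro-4-methoxybenzaldehyde | COc1cc(F)c(C=O)c(Cl)c1
F2 | step 9 | benzyl 4,6-bis(benzyloxy)-3-(3-chloro-2-formyl-5-methoxyphenoxy)-2-[(2-pentyl-1,3-dioxolan-2-yl)methyl]benzoate | COc1cc(Cl)c(C=O)c(Oc2c(OCc3ccccc3)cc(OCc4ccccc4)c(C(=O)OCc5ccccc5)c2CC6(CCCCC)OCCO6)c1
F3 | step 11 | hept-1-yn-1-ylzinc chloride | CCCCCC#C[Zn]Cl
F4 | step 8 | benzyl 4,6-bis(benzyloxy)-3-lithio-2-[(2-pentyl-1,3-dioxolan-2-yl)methyl]benzoate | CCCCCC1(Cc2c([Li])c(OCc3ccccc3)cc(OCc4ccccc4)c2C(=O)OCc2ccccc2)OCCO1
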